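**Plan**

- Retrosynthesis: the stilbene C=C is cut first (Horner–Wadsworth–Emmons) into a ring-A aldehyde and a resorcinol benzylphosphonate; then C2–C3 and O1–C2 of the dioxane ring are cut together, giving a gallate 4-O-acetaldehyde and O-silylated syringaldehyde; finally O4–CH2 is cut back to methyl gallate.
- Enabling feature: in the ring O1–C2(syringyl)–C3(CH2OH)–O4, C2 is a benzylic carbon at aldehyde oxidation level bound to O1, and C3 bears O4 and a one-carbon arm. C2 therefore maps onto the carbonyl carbon of syringaldehyde and C3 onto the α-carbon of an aryloxyacetaldehyde whose free ortho phenol becomes O1.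
- Forward order: gallate 4-O-alkylation and unmasking; the only ring closure (the 1,4-dioxane) in step 4; reduction and silylation; ester to aldehyde; attachment of the styryl arm; global desilylation.
- Stereochemistry: C2 comes from the chiral primary-amine iminium in the oxa-Michael closure; C3 follows by equilibration to trans and is frozen by immediate reduction; the E-alkene comes from the olefination.
- Silyl ethers are used throughout so that the last step needs only buffered fluoride, which spares the 4-hydroxybenzyl aryl ether (C2–O1) and the stilbene.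

Key step: step 4

Abbreviation: TBS = tert-butyldimethylsilyl; TBSO = tert-butyldimethylsilyloxy. Ring positions are numbered O1, C2 (aryl), C3, O4, C4a, C5–C8, C8a throughout.

Assumption: which pseudoenantiomeric cinchona primary amine leads to the (2S) configuration can only be inferred by analogy; 9-amino-9-deoxy-epi-quinine is written, and its quinidine-derived pseudoenantiomer would replace it if the sense of induction proved opposite.

**Step 1**
Reactants: 1 methyl gallate; 2 bromoacetaldehyde diethyl acetal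
Product: 3 methyl 4-(2,2-diethoxyethoxy)-3,5-dihydroxybenzoate
Conditions: KHCO3 (1.2 equiv), KI (cat.), DMF, 90 °C, argon
Reagents that add atoms: none
Why: Williamson etherification in which one equivalent of weak base ionises only the most acidic 4-OH (para to the ester), so the 4-phenoxide displaces the primary bromide, as is established for para-selective mono-alkylation of gallate esters.

**Step 2**
Reactants: 3 methyl 4-(2,2-diethoxyethoxy)-3,5-dihydroxybenzoate
Product: 4 methyl 3,5-dihydroxy-4-(2-oxoethoxy)benzoate (expected mainly as its six-membered cyclic hemiacetal)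
Conditions: 1 M HCl, THF/H2O, 45 °C
Reagents that add atoms: water, O
Why: Acid-catalysed acetal hydrolysis should release the aldehyde, which is stabilised as the lactol with a flanking phenol, while the methyl ester tolerates dilute acid.

**Step 3**
Reactants: 5 syringaldehyde
Product: 6 4-(TBSO)-3,5-dimethoxybenzaldehyde
Conditions: TBSCl, imidazole, DMF, rt
Reagents that add atoms: tert-butyldimethylsilyl chloride, CC(C)(C)[Si](C)(C)Cl
Why: Standard imidazole-promoted O-silylation of a phenol, which leaves the aldehyde untouched.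

**Step 4**
Reactants: 4 methyl 3,5-dihydroxy-4-(2-oxoethoxy)benzoate; 6 4-(TBSO)-3,5-dimethoxybenzaldehyde
Product: 8 methyl (2S,3R)-2-[4-(TBSO)-3,5-dimethoxyphenyl]-3-formyl-5-hydroxy-2,3-dihydro-1,4-benzodioxine-7-carboxylate, via α-aryloxy enal 7 (not isolated)
Conditions: 9-amino-9-deoxy-epi-quinine (20 mol %), TFA (40 mol %), CHCl3/THF, 30 °C, slow addition of 4 to 6 (1.5 equiv); extractive work-up, crude aldehyde used at once
Reagents that add atoms: none
Why: Proposed new method: the primary ammonium salt condenses reversibly with both aldehydes, the enamine of 4 (released from its lactol) adds to the iminium of the non-enolisable aldehyde 6, and loss of amine/water gives the conjugated iminium of enal 7, onto whose β-carbon one of the two equivalent flanking phenols closes by 6-endo-trig oxa-Michael addition before enamine protonation and hydrolysis release 8. The closest known reaction types are amine-catalysed aldol condensation/oxa-Michael domino reactions leading to 2H-chromenes, Mannich-type amine-catalysed cross-condensations to α-substituted cinnamaldehydes, and cinchona primary-amine-catalysed intramolecular oxa-Michael additions of phenols to α-branched iminium acceptors. C2 is controlled by the catalyst, whose protonated quinuclidine should hydrogen-bond the phenol and deliver it to one face of the iminium while the quinoline shields the other. C3 is set afterwards under thermodynamic control, since protonation of the cyclic enamine and easy enolisation of the α-aryloxy aldehyde should lead to the trans (diequatorial) isomer. Cross- over self-condensation is secured by the lactol resting state of 4, its slow addition and an excess of 6, whose twisted 4-silyloxy group leaves the carbonyl reasonably electrophilic; regiochemistry is not in question because the two ring-A phenols are symmetry-equivalent. Because the oxa-Michael step is reversible and would erode the enantiomeric purity, the reaction is stopped once 4 is consumed and the aldehyde is reduced immediately.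

**Step 5**
Reactants: 8 methyl (2S,3R)-2-[4-(TBSO)-3,5-dimethoxyphenyl]-3-formyl-5-hydroxy-2,3-dihydro-1,4-benzodioxine-7-carboxylate
Product: 9 methyl (2S,3S)-2-[4-(TBSO)-3,5-dimethoxyphenyl]-5-hydroxy-3-(hydroxymethyl)-2,3-dihydro-1,4-benzodioxine-7-carboxylate
Conditions: NaBH4, MeOH/THF, −40 to −20 °C
Reagents that add atoms: none
Why: Chemoselective borohydride reduction of the aldehyde (aryl ester and aryl silyl ether inert) at low temperature should remove the enolisable β-aryloxy aldehyde and thereby fix both stereocentres; the descriptor at C3 changes only through the priority change.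

**Step 6**
Reactants: 9 methyl (2S,3S)-2-[4-(TBSO)-3,5-dimethoxyphenyl]-5-hydroxy-3-(hydroxymethyl)-2,3-dihydro-1,4-benzodioxine-7-carboxylate
Product: 10 methyl (2S,3S)-5-(TBSO)-3-[(TBSO)methyl]-2-[4-(TBSO)-3,5-dimethoxyphenyl]-2,3-dihydro-1,4-benzodioxine-7-carboxylate
Conditions: TBSCl (2.6 equiv), imidazole, DMF, rt
Reagents that add atoms: tert-butyldimethylsilyl chloride, CC(C)(C)[Si](C)(C)Cl
Why: Imidazole-promoted silylation should protect the phenol and the primary alcohol in one operation without touching the stereocentres.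

**Step 7**
Reactants: 10 methyl (2S,3S)-5-(TBSO)-3-[(TBSO)methyl]-2-[4-(TBSO)-3,5-dimethoxyphenyl]-2,3-dihydro-1,4-benzodioxine-7-carboxylate
Product: 11 [(2S,3S)-5-(TBSO)-3-[(TBSO)methyl]-2-[4-(TBSO)-3,5-dimethoxyphenyl]-2,3-dihydro-1,4-benzodioxin-7-yl]methanol
Conditions: DIBAL-H (2.5 equiv), CH2Cl2, −78 to −20 °C; Rochelle salt work-up
Reagents that add atoms: none
Why: DIBAL-H reduction of an aryl methyl ester to the benzylic alcohol is routine, and silyl ethers and the ring ethers are inert to the hydride.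

**Step 8**
Reactants: 11 [(2S,3S)-5-(TBSO)-3-[(TBSO)methyl]-2-[4-(TBSO)-3,5-dimethoxyphenyl]-2,3-dihydro-1,4-benzodioxin-7-yl]methanol
Product: 12 (2S,3S)-5-(TBSO)-3-[(TBSO)methyl]-2-[4-(TBSO)-3,5-dimethoxyphenyl]-2,3-dihydro-1,4-benzodioxine-7-carbaldehyde
Conditions: activated MnO2 (excess), CH2Cl2, rt
Reagents that add atoms: none
Why: Manganese dioxide oxidises benzylic alcohols selectively to aldehydes under neutral conditions without over-oxidation or silyl loss.

**Step 9**
Reactants: 13 3,5-dihydroxybenzaldehyde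
Product: 14 3,5-bis(TBSO)benzaldehyde
Conditions: TBSCl (2.4 equiv), imidazole, DMF, rt
Reagents that add atoms: tert-butyldimethylsilyl chloride, CC(C)(C)[Si](C)(C)Cl
Why: Standard imidazole-promoted silylation of both phenols.

**Step 10**
Reactants: 14 3,5-bis(TBSO)benzaldehyde
Product: 15 [3,5-bis(TBSO)phenyl]methanol
Conditions: NaBH4, MeOH, 0 °C
Reagents that add atoms: none
Why: Borohydride reduction of an aryl aldehyde to the benzylic alcohol, short enough at 0 °C to leave aryl silyl ethers intact.

**Step 11**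
Reactants: 15 [3,5-bis(TBSO)phenyl]methanol
Product: 16 3,5-bis(TBSO)benzyl bromide
Conditions: CBr4, PPh3, CH2Cl2, 0 °C
Reagents that add atoms: carbon tetrabromide, BrC(Br)(Br)Br
Why: Appel bromination converts the benzylic alcohol to the bromide under neutral conditions compatible with aryl silyl ethers.

**Step 12**
Reactants: 16 3,5-bis(TBSO)benzyl bromide
Product: 17 diethyl [3,5-bis(TBSO)benzyl]phosphonate
Conditions: P(OEt)3 (neat), 130 °C
Reagents that add atoms: triethyl phosphite, CCOP(OCC)OCC
Why: Michaelis–Arbuzov reaction of a reactive benzylic bromide with triethyl phosphite, driven by loss of bromoethane.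

**Step 13**
Reactants: 12 (2S,3S)-5-(TBSO)-3-[(TBSO)methyl]-2-[4-(TBSO)-3,5-dimethoxyphenyl]-2,3-dihydro-1,4-benzodioxine-7-carbaldehyde; 17 diethyl [3,5-bis(TBSO)benzyl]phosphonate
Product: 18 (2S,3S)-7-{(E)-2-[3,5-bis(TBSO)phenyl]ethenyl}-5-(TBSO)-3-[(TBSO)methyl]-2-[4-(TBSO)-3,5-dimethoxyphenyl]-2,3-dihydro-1,4-benzodioxine
Conditions: NaHMDS, THF, −78 °C to rt
Reagents that add atoms: none
Why: Horner–Wadsworth–Emmons olefination of a non-enolisable aryl aldehyde with a benzylphosphonate anion should give the E-stilbene through reversible addition and syn-elimination, and the non-nucleophilic amide base should spare the aryl silyl ethers and the ring stereocentres, which carry no acidic C–H.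

**Step 14**
Reactants: 18 (2S,3S)-7-{(E)-2-[3,5-bis(TBSO)phenyl]ethenyl}-5-(TBSO)-3-[(TBSO)methyl]-2-[4-(TBSO)-3,5-dimethoxyphenyl]-2,3-dihydro-1,4-benzodioxine
Product: 19 (2S,3S)-7-[(E)-2-(3,5-dihydroxyphenyl)ethenyl]-2-(4-hydroxy-3,5-dimethoxyphenyl)-3-(hydroxymethyl)-2,3-dihydro-1,4-benzodioxin-5-ol (CNP0319597.1)
Conditions: TBAF (6 equiv), AcOH (6 equiv), THF, 0 °C to rt, argon
Reagents that add atoms: none
Why: Fluoride-induced cleavage of the four aryl and one alkyl silyl ethers, buffered with acetic acid so that the liberated phenols stay protonated, which should avoid quinone-methide opening at C2–O1 and oxidation of the stilbene polyphenol.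

**Compound list**

1 | methyl gallate (methyl 3,4,5-trihydroxybenzoate) | COC(=O)c1cc(O)c(O)c(O)c1 | starting material
2 | bromoacetaldehyde diethyl acetal (2-bromo-1,1-diethoxyethane) | CCOC(CBr)OCC | starting material
3 | methyl 4-(2,2-diethoxyethoxy)-3,5-dihydroxybenzoate | CCOC(COc1c(O)cc(C(=O)OC)cc1O)OCC | intermediate
4 | methyl 3,5-dihydroxy-4-(2-oxoethoxy)benzoate (ring-chain tautomer of its cyclic hemiacetal) | COC(=O)c1cc(O)c(OCC=O)c(O)c1 | intermediate
5 | syringaldehyde (4-hydroxy-3,5-dimethoxybenzaldehyde) | COc1cc(C=O)cc(OC)c1O | starting material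
6 | 4-(tert-butyldimethylsilyloxy)-3,5-dimethoxybenzaldehyde | CC(C)(C)[Si](C)(C)Oc1c(OC)cc(C=O)cc1OC | intermediate
7 | methyl 4-{[(Z)-1-formyl-2-[4-(tert-butyldimethylsilyloxy)-3,5-dimethoxyphenyl]ethenyl]oxy}-3,5-dihydroxybenzoate (α-aryloxy enal, formed as its iminium) | COC(=O)c1cc(O)c(O/C(C=O)=C\c2cc(OC)c(O[Si](C)(C)C(C)(C)C)c(OC)c2)c(O)c1 | intermediate
8 | methyl (2S,3R)-2-[4-(tert-butyldimethylsilyloxy)-3,5-dimethoxyphenyl]-3-formyl-5-hydroxy-2,3-dihydro-1,4-benzodioxine-7-carboxylate (trans) | CC(C)(C)[Si](C)(C)Oc1c(OC)cc([C@@H]2Oc3cc(C(=O)OC)cc(O)c3O[C@H]2C=O)cc1OC | intermediate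
9 | methyl (2S,3S)-2-[4-(tert-butyldimethylsilyloxy)-3,5-dimethoxyphenyl]-5-hydroxy-3-(hydroxymethyl)-2,3-dihydro-1,4-benzodioxine-7-carboxylate | CC(C)(C)[Si](C)(C)Oc1c(OC)cc([C@@H]2Oc3cc(C(=O)OC)cc(O)c3O[C@H]2CO)cc1OC | intermediate
10 | methyl (2S,3S)-5-(tert-butyldimethylsilyloxy)-3-[(tert-butyldimethylsilyloxy)methyl]-2-[4-(tert-butyldimethylsilyloxy)-3,5-dimethoxyphenyl]-2,3-dihydro-1,4-benzodioxine-7-carboxylate | CC(C)(C)[Si](C)(C)Oc1c(OC)cc([C@@H]2Oc3cc(C(=O)OC)cc(O[Si](C)(C)C(C)(C)C)c3O[C@H]2CO[Si](C)(C)C(C)(C)C)cc1OC | intermediate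
11 | [(2S,3S)-5-(tert-butyldimethylsilyloxy)-3-[(tert-butyldimethylsilyloxy)methyl]-2-[4-(tert-butyldimethylsilyloxy)-3,5-dimethoxyphenyl]-2,3-dihydro-1,4-benzodioxin-7-yl]methanol | CC(C)(C)[Si](C)(C)Oc1c(OC)cc([C@@H]2Oc3cc(CO)cc(O[Si](C)(C)C(C)(C)C)c3O[C@H]2CO[Si](C)(C)C(C)(C)C)cc1OC | intermediate
12 | (2S,3S)-5-(tert-butyldimethylsilyloxy)-3-[(tert-butyldimethylsilyloxy)methyl]-2-[4-(tert-butyldimethylsilyloxy)-3,5-dimethoxyphenyl]-2,3-dihydro-1,4-benzodioxine-7-carbaldehyde | CC(C)(C)[Si](C)(C)Oc1c(OC)cc([C@@H]2Oc3cc(C=O)cc(O[Si](C)(C)C(C)(C)C)c3O[C@H]2CO[Si](C)(C)C(C)(C)C)cc1OC | intermediate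
13 | 3,5-dihydroxybenzaldehyde | O=Cc1cc(O)cc(O)c1 | starting material
14 | 3,5-bis(tert-butyldimethylsilyloxy)benzaldehyde | CC(C)(C)[Si](C)(C)Oc1cc(C=O)cc(O[Si](C)(C)C(C)(C)C)c1 | intermediate
15 | [3,5-bis(tert-butyldimethylsilyloxy)phenyl]methanol | CC(C)(C)[Si](C)(C)Oc1cc(CO)cc(O[Si](C)(C)C(C)(C)C)c1 | intermediate
16 | 3,5-bis(tert-butyldimethylsilyloxy)benzyl bromide | CC(C)(C)[Si](C)(C)Oc1cc(CBr)cc(O[Si](C)(C)C(C)(C)C)c1 | intermediate
17 | diethyl [3,5-bis(tert-butyldimethylsilyloxy)benzyl]phosphonate | CCOP(=O)(Cc1cc(O[Si](C)(C)C(C)(C)C)cc(O[Si](C)(C)C(C)(C)C)c1)OCC | intermediate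
18 | (2S,3S)-7-{(E)-2-[3,5-bis(tert-butyldimethylsilyloxy)phenyl]ethenyl}-5-(tert-butyldimethylsilyloxy)-3-[(tert-butyldimethylsilyloxy)methyl]-2-[4-(tert-butyldimethylsilyloxy)-3,5-dimethoxyphenyl]-2,3-dihydro-1,4-benzodioxine | CC(C)(C)[Si](C)(C)Oc1c(OC)cc([C@@H]2Oc3cc(/C=C/c4cc(O[Si](C)(C)C(C)(C)C)cc(O[Si](C)(C)C(C)(C)C)c4)cc(O[Si](C)(C)C(C)(C)C)c3O[C@H]2CO[Si](C)(C)C(C)(C)C)cc1OC | intermediate
19 | (2S,3S)-7-[(E)-2-(3,5-dihydroxyphenyl)ethenyl]-2-(4-hydroxy-3,5-dimethoxyphenyl)-3-(hydroxymethyl)-2,3-dihydro-1,4-benzodioxin-5-ol | COc1cc([C@@H]2Oc3cc(/C=C/c4cc(O)cc(O)c4)cc(O)c3O[C@H]2CO)cc(OC)c1O | target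

**Step count**

Total: 14 steps. Longest linear sequence: 9 steps (1, 2, 4, 5, 6, 7, 8, 13, 14).

**Steps most likely to fail**

1. Step 4 (proposed method). The cross-condensation may stall at imine or lactol resting states or be overtaken by self-condensation of 4, and the reversible oxa-Michael addition may deliver low enantiomeric purity. The fallback uses known chemistry, sets out from 6 and 1, and returns at 9. Tin(II) chloride-catalysed Roskamp homologation of 6 with ethyl diazoacetate should give ethyl 3-[4-(tert-butyldimethylsilyloxy)-3,5-dimethoxyphenyl]-3-oxopropanoate F1. Bromination with NBS gives ethyl 2-bromo-3-[4-(tert-butyldimethylsilyloxy)-3,5-dimethoxyphenyl]-3-oxopropanoate F2. The 4-phenoxide of 1 (KHCO3, acetone, rt) displaces bromide from this very reactive electrophile to give methyl 4-({1-[4-(tert-butyldimethylsilyloxy)-3,5-dimethoxyphenyl]-3-ethoxy-1,3-dioxopropan-2-yl}oxy)-3,5-dihydroxybenzoate F3. Sodium borohydride reduces the ketone and the activated α-aryloxy ester, sparing the benzoate, to methyl 4-({1-[4-(tert-butyldimethylsilyloxy)-3,5-dimethoxyphenyl]-1,3-dihydroxypropan-2-yl}oxy)-3,5-dihydroxybenzoate F4 as a diastereomer mixture. Acid (Amberlyst-15 or BF3·OEt2) then ionises the benzylic alcohol and a flanking phenol closes the dioxane ring to the thermodynamically preferred trans isomer. This is formed as the racemate, that is 9 together with methyl (2R,3R)-2-[4-(tert-butyldimethylsilyloxy)-3,5-dimethoxyphenyl]-5-hydroxy-3-(hydroxymethyl)-2,3-dihydro-1,4-benzodioxine-7-carboxylate F5, which is removed by preparative HPLC on a chiral stationary phase. Compound 9 then continues with step 6.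

2. Step 1. The sluggish β,β-dialkoxy bromide needs heat, and under these conditions over-alkylation and 3-O-alkylation may erode the 4-O-selectivity. The fallback sets out from 1 and returns at 4. Peracetylation (Ac2O, pyridine) gives methyl 3,4,5-triacetoxybenzoate F6. The established one-pot cleavage and alkylation of the most labile para-acetate, here with the far more reactive allyl bromide (K2CO3, KI, acetone, reflux), gives methyl 3,5-diacetoxy-4-(prop-2-en-1-yloxy)benzoate F7. Ozonolysis (O3, CH2Cl2/MeOH, −78 °C, then Me2S), which the acetylated electron-poor ring should tolerate, gives methyl 3,5-diacetoxy-4-(2-oxoethoxy)benzoate F8. Brief methanolysis (catalytic K2CO3, MeOH, 0 °C) frees the phenols, which capture the aldehyde as the lactol, and this returns 4.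

3. Step 5. In the basic borohydride medium the β-aryloxy aldehyde may undergo retro-oxa-Michael opening or epimerisation at C3 before it is reduced, with loss of enantiomeric and trans purity. The fallback sets out from 8 and returns at 9. Pinnick oxidation under buffered, weakly acidic conditions (NaClO2, NaH2PO4, 2-methyl-2-butene, t-BuOH/H2O) should give the configurationally more robust (2S,3R)-2-[4-(tert-butyldimethylsilyloxy)-3,5-dimethoxyphenyl]-5-hydroxy-7-(methoxycarbonyl)-2,3-dihydro-1,4-benzodioxine-3-carboxylic acid F9 (ring numbering as in 8). Its carboxyl group is then reduced chemoselectively beside the methyl ester with BH3·SMe2 (THF, 0 °C), giving 9.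

**Further compounds**

F1 | step 4 | ethyl 3-[4-(tert-butyldimethylsilyloxy)-3,5-dimethoxyphenyl]-3-oxopropanoate | CCOC(=O)CC(=O)c1cc(OC)c(O[Si](C)(C)C(C)(C)C)c(OC)c1
F2 | step 4 | ethyl 2-bromo-3-[4-(tert-butyldimethylsilyloxy)-3,5-dimethoxyphenyl]-3-oxopropanoate (racemic) | CCOC(=O)C(Br)C(=O)c1cc(OC)c(O[Si](C)(C)C(C)(C)C)c(OC)c1
F3 | step 4 | methyl 4-({1-[4-(tert-butyldimethylsilyloxy)-3,5-dimethoxyphenyl]-3-ethoxy-1,3-dioxopropan-2-yl}oxy)-3,5-dihydroxybenzoate (racemic) | CCOC(=O)C(Oc1c(O)cc(C(=O)OC)cc1O)C(=O)c1cc(OC)c(O[Si](C)(C)C(C)(C)C)c(OC)c1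
F4 | step 4 | methyl 4-({1-[4-(tert-butyldimethylsilyloxy)-3,5-dimethoxyphenyl]-1,3-dihydroxypropan-2-yl}oxy)-3,5-dihydroxybenzoate (diastereomer mixture, racemic) | COC(=O)c1cc(O)c(OC(CO)C(O)c2cc(OC)c(O[Si](C)(C)C(C)(C)C)c(OC)c2)c(O)c1
F5 | step 4 | methyl (2R,3R)-2-[4-(tert-butyldimethylsilyloxy)-3,5-dimethoxyphenyl]-5-hydroxy-3-(hydroxymethyl)-2,3-dihydro-1,4-benzodioxine-7-carboxylate | CC(C)(C)[Si](C)(C)Oc1c(OC)cc([C@H]2Oc3cc(C(=O)OC)cc(O)c3O[C@@H]2CO)cc1OC
F6 | step 1 | methyl 3,4,5-triacetoxybenzoate | COC(=O)c1cc(OC(C)=O)c(OC(C)=O)c(OC(C)=O)c1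
F7 | step 1 | methyl 3,5-diacetoxy-4-(prop-2-en-1-yloxy)benzoate | COC(=O)c1cc(OC(C)=O)c(OCC=C)c(OC(C)=O)c1
F8 | step 1 | methyl 3,5-diacetoxy-4-(2-oxoethoxy)benzoate | COC(=O)c1cc(OC(C)=O)c(OCC=O)c(OC(C)=O)c1
F9 | step 5 | (2S,3R)-2-[4-(tert-butyldimethylsilyloxy)-3,5-dimethoxyphenyl]-5-hydroxy-7-(methoxycarbonyl)-2,3-dihydro-1,4-benzodioxine-3-carboxylic acid | CC(C)(C)[Si](C)(C)Oc1c(OC)cc([C@@H]2Oc3cc(C(=O)OC)cc(O)c3O[C@H]2C(=O)O)cc1OC
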